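Both C-prenyl bonds are cut at once: C8–CMe2 and C2'–CH2 go back to the 7-O- and 3-O-prenyl ethers of one flavonol.
Enabling feature: the CH2 on C2' is 1,5-related to O3 along O3–C3=C2–C1'=C2' (Claisen to C2, then Cope to C2'), and the quaternary carbon on C8 is ortho to O7 (aromatic Claisen with allyl inversion).
Further cuts: the O3–prenyl bond, ring C (oxidative chalcone cyclisation), the chalcone Cα=Cβ bond (aldol), and the chroman ring on the ring B aldehyde.
Forward: chroman ring first (propargyl ether, chromene, hydrogenation), aldol joins the ring A ketone to the ring B aldehyde, ring C closes, O3 is prenylated, one heating moves both prenyl groups to carbon without closing a ring, MOM removal ends the route.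
Stereochemistry: the target has no stereocentre; the E-chalcone alkene is consumed on ring C closure and the transient sp3 centres of the key step vanish on tautomerisation.

Key step: step 10

Remark: flavonoid numbering is used (C2' of the flavonol is C5 of the chroman unit); the two migrations of step 10 are independent, the intermediates are written with the ring A shift first, and transient compounds 8, 15, 18, 20 and 21 are racemic.

Step 1
Reactants: 1 2,4,6-trihydroxyacetophenone; 2 prenyl bromide (1-bromo-3-methylbut-2-ene)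
Product: 3 2,6-dihydroxy-4-(3-methylbut-2-enyloxy)acetophenone
Conditions: 2 (1.0 equiv), K2CO3 (1.1 equiv), acetone, rt to 50 °C
Reagents that add atoms: none
Why: Williamson ether synthesis in which the weak base ionises only the 4-OH, the one hydroxyl not hydrogen-bonded to the acetyl carbonyl and the most acidic, so one equivalent of bromide should give the 4-O-prenyl ether.

Step 2
Reactants: 3 2,6-dihydroxy-4-(3-methylbut-2-enyloxy)acetophenone
Product: 4 2-hydroxy-6-(methoxymethoxy)-4-(3-methylbut-2-enyloxy)acetophenone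
Conditions: MOMCl (1.1 equiv), i-Pr2NEt, CH2Cl2, 0 °C to rt
Reagents that add atoms: chloromethyl methyl ether (MOMCl), COCCl
Why: MOM acetal formation by O-alkylation of one of the two equivalent hydroxyls, after which the remaining hydroxyl is locked in the hydrogen bond to the ketone and should not react a second time.

Step 3
Reactants: 5 3,4-dihydroxybenzaldehyde; 6 3-chloro-3-methylbut-1-yne
Product: 7 3-hydroxy-4-(2-methylbut-3-yn-2-yloxy)benzaldehyde
Conditions: 6 (1.2 equiv), DBU (1.1 equiv), CuCl2·2H2O (cat.), MeCN, 0 °C to rt, under argon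
Reagents that add atoms: none
Why: Copper-catalysed propargylic etherification of the tertiary propargyl chloride, in which one equivalent of base ionises only the 4-OH, which is para to the formyl group and much more acidic than the 3-OH.

Step 4
Reactants: 7 3-hydroxy-4-(2-methylbut-3-yn-2-yloxy)benzaldehyde
Product: 11 8-hydroxy-2,2-dimethyl-2H-chromene-6-carbaldehyde, via allenyl dienone 8 (not isolated), via allenylphenol 9 (not isolated), via ortho-quinone methide 10 (not isolated)
Conditions: o-dichlorobenzene, 160 °C, under argon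
Reagents that add atoms: none
Why: Aromatic propargyl Claisen rearrangement to C5, the only free ortho carbon, then enolisation, 1,5-hydrogen shift and oxa-6π electrocyclisation, the standard thermal route from aryl 1,1-dimethylpropargyl ethers to 2,2-dimethylchromenes.

Step 5
Reactants: 11 8-hydroxy-2,2-dimethyl-2H-chromene-6-carbaldehyde
Product: 12 8-hydroxy-2,2-dimethylchroman-6-carbaldehyde
Conditions: H2 (1 atm), Pd/C, Ph2S (cat.), EtOAc, rt
Reagents that add atoms: none
Why: Catalytic hydrogenation of the styrene-type chromene alkene, which is much faster than reduction of the electron-rich aryl aldehyde, the more so on sulfide-moderated Pd/C.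

Step 6
Reactants: 12 8-hydroxy-2,2-dimethylchroman-6-carbaldehyde
Product: 13 8-(methoxymethoxy)-2,2-dimethylchroman-6-carbaldehyde
Conditions: MOMCl (1.3 equiv), i-Pr2NEt, CH2Cl2, 0 °C to rt
Reagents that add atoms: chloromethyl methyl ether (MOMCl), COCCl
Why: MOM protection of the single phenol as an acetal that is stable to the hydroxide, peroxide and heat of the later steps.

Step 7
Reactants: 4 2-hydroxy-6-(methoxymethoxy)-4-(3-methylbut-2-enyloxy)acetophenone; 13 8-(methoxymethoxy)-2,2-dimethylchroman-6-carbaldehyde
Product: 14 (E)-1-[2-hydroxy-6-(methoxymethoxy)-4-(3-methylbut-2-enyloxy)phenyl]-3-[8-(methoxymethoxy)-2,2-dimethylchroman-6-yl]prop-2-en-1-one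
Conditions: KOH (50% aq.), EtOH, rt
Reagents that add atoms: none
Why: Claisen–Schmidt condensation of the acetophenone enolate with the non-enolisable aldehyde, the E-enone arising by E1cB dehydration of the aldol, with the MOM and prenyl ethers inert to hydroxide.

Step 8
Reactants: 14 the 2'-hydroxychalcone of step 7
Product: 16 3-hydroxy-5-(methoxymethoxy)-2-[8-(methoxymethoxy)-2,2-dimethylchroman-6-yl]-7-(3-methylbut-2-enyloxy)-4H-chromen-4-one, via trans-3-hydroxyflavanone 15 (not isolated)
Conditions: H2O2 (30% aq.), NaOH (2 M aq.), MeOH–THF, 0 °C to rt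
Reagents that add atoms: hydrogen peroxide, OO
Why: Algar–Flynn–Oyamada oxidative cyclisation, in which the 2'-phenoxide closes ring C on the enone β-carbon with oxygenation of the α-carbon and more peroxide dehydrogenates the dihydroflavonol, while the isolated electron-rich prenyl alkene is not attacked by alkaline peroxide.

Step 9
Reactants: 16 the 3-hydroxyflavone of step 8; 2 prenyl bromide
Product: 17 5-(methoxymethoxy)-2-[8-(methoxymethoxy)-2,2-dimethylchroman-6-yl]-3,7-bis(3-methylbut-2-enyloxy)-4H-chromen-4-one
Conditions: 2 (1.3 equiv), K2CO3, DMF, rt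
Reagents that add atoms: none
Why: Williamson ether synthesis at the only free hydroxyl, the acidic enolic 3-OH of the flavonol.

Step 10
Reactants: 17 the 3,7-bis(prenyloxy)flavone of step 9
Product: 22 3,7-dihydroxy-5-(methoxymethoxy)-2-[8-(methoxymethoxy)-2,2-dimethyl-5-(3-methylbut-2-enyl)chroman-6-yl]-8-(2-methylbut-3-en-2-yl)-4H-chromen-4-one, via ring A dienone 18 (not isolated), via mono-rearranged phenol 19 (not isolated), via chroman-3,4-dione 20 (not isolated), via ring B isotoluene 21 (not isolated)
Conditions: PhNEt2 (degassed), 195 °C, sealed tube, under argon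
Reagents that add atoms: none
Why: Proposed new method: on heating, the 7-O-prenyl ether should undergo an aromatic Claisen [3,3] shift with allyl inversion to C8 (dienone 18) and enolise to phenol 19, while the 3-O-prenyl ether, an allyl vinyl ether through O3–C3=C2, should shift [3,3] to C2 and give the non-enolisable 2-aryl-2-(1,1-dimethylallyl)chroman-3,4-dione 20, whose weak C2–CMe2 bond sits in the 1,5-diene CH2=CH–CMe2–C2–C1'=C2', so that a Cope [3,3] shift carries the CH2 terminus to C2' as a normal prenyl group (21) and hydrogen transfer from C2' to O3 restores aromatic ring B and the flavonol, which drains the reversible first shift. The closest known reaction type is the para-Claisen (Claisen–Cope) rearrangement of ortho-blocked aryl prenyl ethers, together with the Claisen rearrangement of 3-allyloxy-4-pyranones and 3-allyloxychromones to C2; the ring A half is the known ortho-Claisen rearrangement of 7-prenyloxyflavones. No ring is closed and no stereocentre remains, because the transient centres at C8, C2 and C2' are erased by tautomerisation. The step needs C8 over C6 and C2' over C6': the first should follow from the bond fixation of chromones (higher double-bond character of C7–C8) with the 5-oxygen held as a non-chelated ether, the second from C2' being para to the 5'-oxygen donor, the site favoured in Claisen shifts of meta-donor arenes, while C6' lies beside the OMOM group. The two migrations do not interfere, so one heating operation should set both hindered C-prenyl groups.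

Step 11
Reactants: 22 the 5,5'-bis-MOM ether of broussoflavonol E
Product: 23 broussoflavonol E, 3,5,7-trihydroxy-2-[8-hydroxy-2,2-dimethyl-5-(3-methylbut-2-enyl)chroman-6-yl]-8-(2-methylbut-3-en-2-yl)-4H-chromen-4-one
Conditions: HCl (about 1 M) in MeOH–THF, 40 °C
Reagents that add atoms: none
Why: Acid-catalysed acetal methanolysis of both MOM ethers under dilute acid, which should spare the prenyl group (no ortho hydroxyl to cyclise on) and the 1,1-dimethylallyl group (only a secondary cation available).

Compound list
1 | 2,4,6-trihydroxyacetophenone | CC(=O)c1c(O)cc(O)cc1O | starting material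
2 | prenyl bromide (1-bromo-3-methylbut-2-ene) | CC(C)=CCBr | starting material
3 | 2,6-dihydroxy-4-(3-methylbut-2-enyloxy)acetophenone | CC(=O)c1c(O)cc(OCC=C(C)C)cc1O | intermediate
4 | 2-hydroxy-6-(methoxymethoxy)-4-(3-methylbut-2-enyloxy)acetophenone | CC(=O)c1c(O)cc(OCC=C(C)C)cc1OCOC | intermediate
5 | 3,4-dihydroxybenzaldehyde | O=Cc1ccc(O)c(O)c1 | starting material
6 | 3-chloro-3-methylbut-1-yne | C#CC(C)(C)Cl | starting material
7 | 3-hydroxy-4-(2-methylbut-3-yn-2-yloxy)benzaldehyde | C#CC(C)(C)Oc1ccc(C=O)cc1O | intermediate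
8 | 5-hydroxy-3-(3-methylbuta-1,2-dienyl)-4-oxocyclohexa-1,5-diene-1-carbaldehyde (allenyl dienone, racemic, transient) | CC(C)=C=CC1C=C(C=O)C=C(O)C1=O | intermediate
9 | 3,4-dihydroxy-5-(3-methylbuta-1,2-dienyl)benzaldehyde (allenylphenol, transient) | O=Cc1cc(O)c(O)c(C=C=C(C)C)c1 | intermediate
10 | (3Z)-5-hydroxy-3-(3-methylbut-2-enylidene)-4-oxocyclohexa-1,5-diene-1-carbaldehyde (ortho-quinone methide, transient) | O=CC1=C/C(=C/C=C(C)C)C(=O)C(O)=C1 | intermediate
11 | 8-hydroxy-2,2-dimethyl-2H-chromene-6-carbaldehyde | CC1(C)C=Cc2cc(C=O)cc(O)c2O1 | intermediate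
12 | 8-hydroxy-2,2-dimethylchroman-6-carbaldehyde | CC1(C)CCc2cc(C=O)cc(O)c2O1 | intermediate
13 | 8-(methoxymethoxy)-2,2-dimethylchroman-6-carbaldehyde | CC1(C)CCc2cc(C=O)cc(OCOC)c2O1 | intermediate
14 | (E)-1-[2-hydroxy-6-(methoxymethoxy)-4-(3-methylbut-2-enyloxy)phenyl]-3-[8-(methoxymethoxy)-2,2-dimethylchroman-6-yl]prop-2-en-1-one | COCOc1cc(OCC=C(C)C)cc(O)c1C(=O)/C=C/c1cc(OCOC)c2OC(C)(C)CCc2c1 | intermediate
15 | trans-3-hydroxy-5-(methoxymethoxy)-2-[8-(methoxymethoxy)-2,2-dimethylchroman-6-yl]-7-(3-methylbut-2-enyloxy)chroman-4-one (racemic, the 2R,3R enantiomer drawn, transient) | O=C1c2c(OCOC)cc(OCC=C(C)C)cc2O[C@H](c2cc(OCOC)c3OC(C)(C)CCc3c2)[C@H]1O | intermediate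
16 | 3-hydroxy-5-(methoxymethoxy)-2-[8-(methoxymethoxy)-2,2-dimethylchroman-6-yl]-7-(3-methylbut-2-enyloxy)-4H-chromen-4-one | COCOc1cc(OCC=C(C)C)cc2oc(-c3cc(OCOC)c4OC(C)(C)CCc4c3)c(O)c(=O)c12 | intermediate
17 | 5-(methoxymethoxy)-2-[8-(methoxymethoxy)-2,2-dimethylchroman-6-yl]-3,7-bis(3-methylbut-2-enyloxy)-4H-chromen-4-one | COCOc1cc(OCC=C(C)C)cc2oc(-c3cc(OCOC)c4OC(C)(C)CCc4c3)c(OCC=C(C)C)c(=O)c12 | intermediate
18 | 5-(methoxymethoxy)-2-[8-(methoxymethoxy)-2,2-dimethylchroman-6-yl]-8-(2-methylbut-3-en-2-yl)-3-(3-methylbut-2-enyloxy)-8H-chromene-4,7-dione (ring A dienone, racemic, transient) | C=CC(C)(C)C1C(=O)C=C(OCOC)C2=C1OC(c1cc(OCOC)c3OC(C)(C)CCc3c1)=C(OCC=C(C)C)C2=O | intermediate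
19 | 7-hydroxy-5-(methoxymethoxy)-2-[8-(methoxymethoxy)-2,2-dimethylchroman-6-yl]-8-(2-methylbut-3-en-2-yl)-3-(3-methylbut-2-enyloxy)-4H-chromen-4-one (transient) | C=CC(C)(C)c1c(O)cc(OCOC)c2c(=O)c(OCC=C(C)C)c(-c3cc(OCOC)c4OC(C)(C)CCc4c3)oc12 | intermediate
20 | 7-hydroxy-5-(methoxymethoxy)-2-[8-(methoxymethoxy)-2,2-dimethylchroman-6-yl]-2,8-bis(2-methylbut-3-en-2-yl)chroman-3,4-dione (racemic, transient) | C=CC(C)(C)c1c(O)cc(OCOC)c2C(=O)C(=O)C(c3cc(OCOC)c4OC(C)(C)CCc4c3)(C(C)(C)C=C)Oc12 | intermediate
21 | 7-hydroxy-5-(methoxymethoxy)-2-[8-(methoxymethoxy)-2,2-dimethyl-5-(3-methylbut-2-enyl)-3,4-dihydro-2H-chromen-6(5H)-ylidene]-8-(2-methylbut-3-en-2-yl)chroman-3,4-dione (ring B isotoluene, racemic, exocyclic alkene geometry not fixed, transient) | C=CC(C)(C)c1c(O)cc(OCOC)c2C(=O)C(=O)C(=C3C=C(OCOC)C4=C(CCC(C)(C)O4)C3CC=C(C)C)Oc12 | intermediate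
22 | 3,7-dihydroxy-5-(methoxymethoxy)-2-[8-(methoxymethoxy)-2,2-dimethyl-5-(3-methylbut-2-enyl)chroman-6-yl]-8-(2-methylbut-3-en-2-yl)-4H-chromen-4-one | C=CC(C)(C)c1c(O)cc(OCOC)c2c(=O)c(O)c(-c3cc(OCOC)c4c(c3CC=C(C)C)CCC(C)(C)O4)oc12 | intermediate
23 | broussoflavonol E, 3,5,7-trihydroxy-2-[8-hydroxy-2,2-dimethyl-5-(3-methylbut-2-enyl)chroman-6-yl]-8-(2-methylbut-3-en-2-yl)-4H-chromen-4-one | C=CC(C)(C)c1c(O)cc(O)c2c(=O)c(O)c(-c3cc(O)c4c(c3CC=C(C)C)CCC(C)(C)O4)oc12 | target

Total step count: 11 steps.
Longest linear sequence: 9 steps (from 5 through steps 3 to 11); the ring A branch (steps 1 and 2) joins at step 7.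

Steps most likely to fail

1. Step 10 (new method). Three processes threaten it.
- The [3,3] shift from O3 to C2 must join two fully substituted carbons, so C–O cleavage of the 3-O-prenyl ether (loss of the prenyl group or unselective recombination) may outrun it.
- The Cope shift may deliver the allyl group to C6' instead of C2'.
- The ring A shift may go partly to C6, or the new ortho-(1,1-dimethylallyl)phenol may cyclise on prolonged heating.

Fallback with known chemistry, setting out from aldehyde 13 (with acetophenone 4) and returning at 22: the C2' prenyl group is put on ring B before the flavonol is built, so only the known ring A shift is left for the end. Bromination of 13 with NBS in DMF should go para to the OMOM group and ortho to the ring alkyl carbon, the pattern of 6-bromoveratraldehyde, to give 5-bromo-8-(methoxymethoxy)-2,2-dimethylchroman-6-carbaldehyde F1. Suzuki–Miyaura coupling of the bromide with prenylboronic acid pinacol ester (Pd(OAc)2, a bulky biarylphosphine chosen for coupling at the CH2 terminus, K3PO4, THF–H2O) would give 8-(methoxymethoxy)-2,2-dimethyl-5-(3-methylbut-2-enyl)chroman-6-carbaldehyde F2. Claisen–Schmidt condensation with 4 (KOH, EtOH) would give the C2'-prenylated chalcone F3, and Algar–Flynn–Oyamada oxidation (H2O2, NaOH) the C2'-prenylated 7-prenyloxyflavonol F4. The ortho-Claisen rearrangement of its single 7-O-prenyl ether (PhNEt2, 200 °C) would then give 22.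

2. Step 8. With the 6'-alkoxy group present, 5-exo attack of the phenoxide at the α-carbon (aurone formation) may compete with the 6-endo closure that leads to the flavonol.

Fallback, setting out from chalcone 14 and returning at 16: ring C is closed first and the 3-oxygen is added afterwards. Oxidative cyclisation of 14 with catalytic I2 in DMSO at about 120 °C would give 5-(methoxymethoxy)-2-[8-(methoxymethoxy)-2,2-dimethylchroman-6-yl]-7-(3-methylbut-2-enyloxy)-4H-chromen-4-one F5. Lithiation at C3 with LiN(i-Pr)2 in THF at −78 °C, trapping with B(OMe)3 and oxidation of the boronate with alkaline H2O2 would then install the 3-hydroxyl and give 16.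

3. Step 1. The phloroglucinol-type phenoxide is ambident and the product is still a phenol, so over-alkylation and C-prenylation may erode the yield of the mono-ether.

Fallback, setting out from 1 and returning at 3: Mitsunobu etherification of 1 with 3-methylbut-2-en-1-ol (PPh3, diisopropyl azodicarboxylate, THF, 0 °C). The alcohol is activated instead of the phenol being ionised, which removes the C-alkylation pathway, and only the acidic non-chelated 4-OH should react. No new compound is made on this way (entry F0).

Further compounds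
F1 | step 10 | 5-bromo-8-(methoxymethoxy)-2,2-dimethylchroman-6-carbaldehyde | CC1(C)CCc2c(Br)c(C=O)cc(OCOC)c2O1
F2 | step 10 | 8-(methoxymethoxy)-2,2-dimethyl-5-(3-methylbut-2-enyl)chroman-6-carbaldehyde | CC(C)=CCc1c(C=O)cc(OCOC)c2OC(C)(C)CCc12
F3 | step 10 | (E)-1-[2-hydroxy-6-(methoxymethoxy)-4-(3-methylbut-2-enyloxy)phenyl]-3-[8-(methoxymethoxy)-2,2-dimethyl-5-(3-methylbut-2-enyl)chroman-6-yl]prop-2-en-1-one | COCOc1cc(OCC=C(C)C)cc(O)c1C(=O)/C=C/c1cc(OCOC)c2OC(C)(C)CCc2c1CC=C(C)C
F4 | step 10 | 3-hydroxy-5-(methoxymethoxy)-2-[8-(methoxymethoxy)-2,2-dimethyl-5-(3-methylbut-2-enyl)chroman-6-yl]-7-(3-methylbut-2-enyloxy)-4H-chromen-4-one | COCOc1cc(OCC=C(C)C)cc2oc(-c3cc(OCOC)c4OC(C)(C)CCc4c3CC=C(C)C)c(O)c(=O)c12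
F5 | step 8 | 5-(methoxymethoxy)-2-[8-(methoxymethoxy)-2,2-dimethylchroman-6-yl]-7-(3-methylbut-2-enyloxy)-4H-chromen-4-one | COCOc1cc(OCC=C(C)C)cc2oc(-c3cc(OCOC)c4OC(C)(C)CCc4c3)cc(=O)c12
F0 | step 1 | none | none
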